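From the first reading at 0.833 d on, grey stands level, with tetra adduct averaging 57.7 % and triple product 19.8 %, each reading carrying a scatter of 1 percentage point. Taking that level as the end state, with reagent as the limiting reagent, it can be balanced twice. By substrate, 22.5 % of the charge lies outside those two forms. By reagent, the two forms hold 2.90 of the 3.06 equivalents charged, so 0.163 equivalents remain for that remainder. This is less than one reagent per substrate there, so about 6.23 % or more, as a reading with the scatter of its readings, is the unloaded share, the part of the substrate charged that carries no reagent, read as the remainder minus the equivalents left.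

common to all: substrate 0.31 M
- red: reagent 0.12 M; run made earlier
- ochre: reagent 0.45 M; run made earlier
- grey: reagent 0.95 M; run made earlier
- alder: reagent 0.155 M; time 4.0 d
- elm: reagent 0.310 M; time 4.0 d
- birch: reagent 1.24 M; time 4.0 d

| run | time / d | tetra adduct / % | triple product / % |
|---|---|---|---|
| red | 0.333 | 0 | 0 |
| red | 0.625 | 0 | 1.8 |
| red | 1.04 | 0 | 0 |
| red | 2.00 | 0.9 | 0 |
| red | 4.00 | 0 | 2.0 |
| ochre | 0.833 | 6.9 | 15.9 |
| ochre | 1.67 | 6.2 | 14.2 |
| ochre | 2.50 | 6.0 | 17.2 |
| ochre | 3.00 | 6.5 | 15.4 |
| ochre | 4.00 | 3.9 | 16.6 |
| grey | 0.833 | 58.4 | 19.4 |
| grey | 1.67 | 58.3 | 19.7 |
| grey | 2.50 | 56.3 | 20.8 |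
| grey | 3.00 | 58.0 | 19.6 |
| grey | 4.00 | 57.6 | 19.3 |

(readings scatter by 1 percentage point)

- the earlier runs were read with a standard deviation of 1 points

* which of these holds the largest part of the substrate at the end of alder (tetra adduct / triple product / substrate / mono adduct / double product)
* which of these holds the largest part of the substrate at the end of elm (tetra adduct / triple product / substrate / mono adduct / double product)
* which of these holds the largest part of the substrate at the end of birch (tetra adduct / triple product / substrate / mono adduct / double product)
* amount of tetra adduct at the end of birch, in percent of the substrate charged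

Birch is charged 4.00 equivalents, and counting reagent allows tetra adduct on the whole charge, 100 %. Taking the unloaded share read in grey as the same in birch, an assumption, puts tetra adduct in birch at about 93.8 % or below. The two ways part, and the reagent count is taken here as the one that cheats, as it puts reagent on each substrate, which the readings of grey do not show. The reckoning here commits to 93.8 % as an estimated upper mark.

The forecast names substrate for alder, substrate for elm and tetra adduct for birch, with 93 % of tetra adduct in birch, on its own ground that “exact stoichiometry leaves a slow second-order tail”.

The flask gives substrate for alder, mono adduct for elm, where substrate stands at 0 %, and tetra adduct for birch, with 88.7 % of tetra adduct.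

    reagent + double product → triple product + by-product (k = 0.110 M⁻¹ min⁻¹)
    substrate + reagent → mono adduct + by-product (k = 0.150 M⁻¹ min⁻¹)
    reagent + mono adduct → double product + by-product (k = 0.0600 M⁻¹ min⁻¹)
    substrate + mono adduct → side product (k = 0.0850 M⁻¹ min⁻¹)
    reagent + triple product → tetra adduct + by-product (k = 0.0500 M⁻¹ min⁻¹)

Birch ends with 9.9 % of its reagent and 0 % of its substrate left, and the same balance gives an unloaded share of 5.64 %. That is half of its 11.3 % side product, which counts two substrates and holds one reagent. A neighbour of birch charged with 0.50 M of reagent ends with 0 % of reagent, 8.55 % of tetra adduct, 18.9 % of triple product and 15.5 % of double product. With double product counted for its two adducts, the balance gives 17.6 %, half of the 35.2 % side product in that neighbour.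

The data were generated by integration from invented constants; noise was put on by code.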